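**Retrosynthetic overview**
1. The target is (4R,5R,9R,10R)-19-acetoxy-20-oxo-ent-labda-8(17),13-dien-16,15-olide; the last disconnection is C12–C13 (Negishi coupling of a C12 zinc reagent with purchased 3-bromofuran-2(5H)-one).
2. Rings A and B are disconnected together to an acyclic 2-substituted acrolein: a C2 radical closes ring A through the C1–C2 bond, the resulting C10 radical closes ring B through the C9–C10 bond, and loss of PhS from C17 leaves the 8(17)-methylene (ring A, then ring B, in one flask).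
3. Enabling feature: the formyl carbon C20 sits on the ring-fusion carbon C10 next to C1, so C1=C10–C20=O is an acrolein whose terminus C1 accepts the C2 radical and whose α-formyl C10 radical is matched to the electron-rich C8=C9 alkene; the exocyclic C17 on ring B marks where an allylic leaving group can sit.
4. C4 and C5 are set by a Mukaiyama–Michael addition of the ketene acetal of α-methyl-γ-butyrolactone (C2, C3, C4, C18, C19) to a C20–C10=C5 enal; selenolate opening of the lactone gives the C2 radical precursor and C19 at the acid level, and C1 is added as formaldehyde.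
5. The enal chain (C5–C12 with C17) comes from 2-bromoallyl alcohol and 3-silyloxypropanal; a Johnson–Claisen rearrangement fixes the C8=C9 geometry.

Key step: step 13

Remark: C-numbers (C1–C20) are the labdane numbers of the target; TBS = tert-butyldimethylsilyl. Compounds 4, 5 and 10 are racemic; their stereocentres are erased in steps 3 and 6.
Assumption: the iminium ion of the (2R,5R)-imidazolidinone is attacked on the face that gives the 5S configuration of 13, by analogy with the usual facial sense of this catalyst class with β-alkyl enals; the mirror-image catalyst would be used if the sense were the opposite.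

**Step 1**
Reactants: 1 2-bromoprop-2-en-1-ol; 2 3-[(tert-butyldimethylsilyl)oxy]propanal
Product: 4 5-[(tert-butyldimethylsilyl)oxy]-2-methylidenepentane-1,3-diol (racemic), via dilithio reagent 3 (not isolated)
Conditions: t-BuLi (3.1 equiv), Et2O, −78 → 0 °C; then 2, −78 °C; H2O
Reagents that add atoms: none
Why: Bromine–lithium exchange on the lithium alkoxide of 1 gives the O,2-dilithio reagent, whose vinyl carbanion adds 1,2 to aldehyde 2 (organolithium addition); the carbinol centre is formed racemic and is erased in step 3.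

**Step 2**
Reactants: 4 5-[(tert-butyldimethylsilyl)oxy]-2-methylidenepentane-1,3-diol
Product: 5 5-[(tert-butyldimethylsilyl)oxy]-2-[(phenylsulfanyl)methyl]pent-1-en-3-ol (racemic)
Conditions: PhSSPh, n-Bu3P, pyridine, 0 °C → rt
Reagents that add atoms: diphenyl disulfide, c1ccccc1SSc1ccccc1
Why: Disulfide/phosphine redox condensation converts the unhindered primary allylic hydroxyl selectively into the phenyl sulfide through its oxyphosphonium ion, and SN2 and SN2′ attack give the same product because the two allylic CH2 termini are equivalent.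

**Step 3**
Reactants: 5 5-[(tert-butyldimethylsilyl)oxy]-2-[(phenylsulfanyl)methyl]pent-1-en-3-ol
Product: 7 ethyl (4Z)-7-[(tert-butyldimethylsilyl)oxy]-4-[(phenylsulfanyl)methyl]hept-4-enoate, via ketene acetal 6 (not isolated)
Conditions: MeC(OEt)3 (neat, excess), EtCO2H (cat.), 140 °C, EtOH distilled off
Reagents that add atoms: triethyl orthoacetate, CC(OCC)(OCC)OCC
Why: Johnson–Claisen rearrangement through ketene acetal 6, in which the chair transition state with the C11 chain equatorial should give the trisubstituted C8=C9 alkene with C7 and C11 trans.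

**Step 4**
Reactants: 7 ethyl (4Z)-7-[(tert-butyldimethylsilyl)oxy]-4-[(phenylsulfanyl)methyl]hept-4-enoate
Product: 8 (4Z)-7-[(tert-butyldimethylsilyl)oxy]-4-[(phenylsulfanyl)methyl]hept-4-enal
Conditions: i-Bu2AlH (1.05 equiv), CH2Cl2, −78 °C; aq. sodium potassium tartrate
Reagents that add atoms: none
Why: Partial ester reduction, in which the tetrahedral aluminium hemiacetal is stable at −78 °C and releases the C5 aldehyde only on work-up.

**Step 5**
Reactants: 8 (4Z)-7-[(tert-butyldimethylsilyl)oxy]-4-[(phenylsulfanyl)methyl]hept-4-enal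
Product: 9 (2E,6Z)-9-[(tert-butyldimethylsilyl)oxy]-6-[(phenylsulfanyl)methyl]nona-2,6-dienal
Conditions: Ph3P=CHCHO (1.1 equiv), toluene, 80 °C
Reagents that add atoms: (triphenyl-λ5-phosphanylidene)acetaldehyde, O=CC=P(c1ccccc1)(c1ccccc1)c1ccccc1
Why: Wittig reaction with the stabilised formyl ylide should give the (E)-enal (C20, C10, C5) and stop after one homologation because the enal product is less electrophilic than 8.

**Step 6**
Reactants: 10 3-methyloxolan-2-one (α-methyl-γ-butyrolactone, racemic)
Product: 12 tert-butyl(dimethyl)[(3-methyl-4,5-dihydrofuran-2-yl)oxy]silane, via lithium enolate 11 (not isolated)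
Conditions: LiN(i-Pr)2, THF, −78 °C; then t-BuMe2SiCl, DMPU, −78 → 0 °C
Reagents that add atoms: tert-butyl(chloro)dimethylsilane, CC(C)(C)[Si](C)(C)Cl
Why: O-silylation of the lactone enolate gives a cyclic silyl ketene acetal whose geometry is fixed by the ring.

**Step 7**
Reactants: 9 (2E,6Z)-9-[(tert-butyldimethylsilyl)oxy]-6-[(phenylsulfanyl)methyl]nona-2,6-dienal; 12 tert-butyl(dimethyl)[(3-methyl-4,5-dihydrofuran-2-yl)oxy]silane
Product: 14 (3R)-3-{(3S,6Z)-9-[(tert-butyldimethylsilyl)oxy]-1,1-dimethoxy-6-[(phenylsulfanyl)methyl]non-6-en-3-yl}-3-methyloxolan-2-one, via aldehyde 13 (not isolated)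
Conditions: (2R,5R)-5-benzyl-2-tert-butyl-3-methylimidazolidin-4-one·CF3CO2H (20 mol%), H2O (2 equiv), CH2Cl2, −40 °C; then HC(OMe)3, MeOH, PPTS, 0 °C
Reagents that add atoms: trimethyl orthoformate, COC(OC)OC; methanol, CO
Why: Iminium-catalysed Mukaiyama–Michael addition, in which the benzyl group of the catalyst shields one face of the (E)-iminium ion so that C4 of 12 bonds to C5 on the open face (5S), and in the open antiperiplanar transition state the tied-back ring methylene C3 rather than the methyl group should take the crowded position between C6 and C10 (4R), after which the aldehyde is masked in the same flask as its dimethyl acetal.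

**Step 8**
Reactants: 14 (3R)-3-{(3S,6Z)-9-[(tert-butyldimethylsilyl)oxy]-1,1-dimethoxy-6-[(phenylsulfanyl)methyl]non-6-en-3-yl}-3-methyloxolan-2-one
Product: 15 (2R,3S,6Z)-9-[(tert-butyldimethylsilyl)oxy]-3-(2,2-dimethoxyethyl)-2-methyl-6-[(phenylsulfanyl)methyl]-2-[2-(phenylselanyl)ethyl]non-6-enoic acid
Conditions: PhSeH, NaH, DMF, 0 → 110 °C; then AcOH (to pH 5)
Reagents that add atoms: benzeneselenol, [SeH]c1ccccc1
Why: SN2 ring opening of the γ-lactone at its O–CH2 carbon (C2) by the soft selenolate (O-alkyl cleavage) places the radical precursor on C2 and frees C19 as the acid without touching the quaternary centre.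

**Step 9**
Reactants: 15 (2R,3S,6Z)-9-[(tert-butyldimethylsilyl)oxy]-3-(2,2-dimethoxyethyl)-2-methyl-6-[(phenylsulfanyl)methyl]-2-[2-(phenylselanyl)ethyl]non-6-enoic acid
Product: 16 (2R,3S,6Z)-9-[(tert-butyldimethylsilyl)oxy]-3-(2,2-dimethoxyethyl)-2-methyl-6-[(phenylsulfanyl)methyl]-2-[2-(phenylselanyl)ethyl]non-6-en-1-ol
Conditions: LiAlH4, THF, 0 → 50 °C; H2O, then aq. NaOH
Reagents that add atoms: none
Why: Hydride reduction of the hindered carboxylic acid to the neopentyl C19 alcohol, to which selenide, sulfide, acetal, silyl ether and the isolated alkene are inert.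

**Step 10**
Reactants: 16 (2R,3S,6Z)-9-[(tert-butyldimethylsilyl)oxy]-3-(2,2-dimethoxyethyl)-2-methyl-6-[(phenylsulfanyl)methyl]-2-[2-(phenylselanyl)ethyl]non-6-en-1-ol
Product: 17 (2R,3S,6Z)-9-[(tert-butyldimethylsilyl)oxy]-3-(2,2-dimethoxyethyl)-2-methyl-6-[(phenylsulfanyl)methyl]-2-[2-(phenylselanyl)ethyl]non-6-en-1-yl acetate
Conditions: Ac2O, pyridine, DMAP (cat.), CH2Cl2, rt
Reagents that add atoms: acetic anhydride, CC(=O)OC(C)=O
Why: DMAP-catalysed acylation installs the C19 acetate of the target on the only free hydroxyl.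

**Step 11**
Reactants: 17 (2R,3S,6Z)-9-[(tert-butyldimethylsilyl)oxy]-3-(2,2-dimethoxyethyl)-2-methyl-6-[(phenylsulfanyl)methyl]-2-[2-(phenylselanyl)ethyl]non-6-en-1-yl acetate
Product: 18 (2R,3S,6Z)-9-hydroxy-2-methyl-3-(2-oxoethyl)-6-[(phenylsulfanyl)methyl]-2-[2-(phenylselanyl)ethyl]non-6-en-1-yl acetate
Conditions: 1 M HCl, THF, rt
Reagents that add atoms: water, O
Why: Acid hydrolysis cleaves the dimethyl acetal and the primary silyl ether together, while the neopentyl acetate, the selenide and the allyl sulfide should survive.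

**Step 12**
Reactants: 18 (2R,3S,6Z)-9-hydroxy-2-methyl-3-(2-oxoethyl)-6-[(phenylsulfanyl)methyl]-2-[2-(phenylselanyl)ethyl]non-6-en-1-yl acetate
Product: 19 (2R,3R,6Z)-9-hydroxy-2-methyl-3-(3-oxoprop-1-en-2-yl)-6-[(phenylsulfanyl)methyl]-2-[2-(phenylselanyl)ethyl]non-6-en-1-yl acetate
Conditions: aq. CH2O (37%), pyrrolidine (10 mol%), EtCO2H (10 mol%), i-PrOH, 45 °C
Reagents that add atoms: formaldehyde, C=O
Why: Amine-catalysed Mannich condensation and elimination (α-methylenation of an α-unbranched aldehyde) adds C1 as the methylene terminus of the 2-substituted acrolein; C5 is untouched (its descriptor changes only by priority).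

**Step 13**
Reactants: 19 (2R,3R,6Z)-9-hydroxy-2-methyl-3-(3-oxoprop-1-en-2-yl)-6-[(phenylsulfanyl)methyl]-2-[2-(phenylselanyl)ethyl]non-6-en-1-yl acetate
Product: 23 (4R,5R,9R,10R)-19-acetoxy-12-hydroxy-13,14,15,16-tetranor-ent-labd-8(17)-en-20-al, via C2 radical 20 (not isolated), via C10 radical 21 (not isolated), via C8 radical 22 (not isolated)
Conditions: Bu3SnSnBu3 (1.5 equiv), hν (sunlamp, Pyrex), degassed PhH (0.005 M), 80 °C
Reagents that add atoms: none
Why: Proposed new method: Bu3Sn• (from photolysis of Bu3SnSnBu3) abstracts PhSe from C2; the nucleophilic primary radical 20 adds to the unsubstituted terminus C1 of the acrolein (6-endo-trig, ring A), the electrophilic α-formyl radical 21 at C10 adds to C9 of the electron-rich trisubstituted allyl sulfide (6-endo-trig, ring B), and tertiary radical 22 expels PhS• to leave the 8(17)-methylene, PhS• being turned back into Bu3Sn• by the distannane, so that no hydrogen donor or reductant is present to intercept 21 before the slower second closure. The closest known reaction types are the 6-endo cyclisation of 5-hexenyl radicals onto α-substituted acrylates, polarity-alternating radical polyene cyclisations that place a nitrile or carbonyl group at a trans ring fusion, and radical allylation by addition–fragmentation of allyl sulfides; their combination on a 2-alkylacrolein has not been described. C10 and C9 are set in the second closure through a chair–chair transition state: ring A carries the C6 chain equatorial and the acetoxymethyl group axial, which blocks the α face of the planar C10 radical, so C9 should bond on the β face and push the formyl group axial (trans ring fusion, C19 and C20 syn-diaxial), while the C8=C9 geometry (C7 and C11 trans) places the C11 chain equatorial. The step needs endo closure twice and chemoselective abstraction at selenium: the formyl group on C10 directs the first attack to C1, the fully substituted C8 directs the second attack to C9, and abstraction of PhSe by Bu3Sn• is irreversible whereas its addition to the sulfide alkene or the enal is reversible.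

**Step 14**
Reactants: 23 (4R,5R,9R,10R)-19-acetoxy-12-hydroxy-13,14,15,16-tetranor-ent-labd-8(17)-en-20-al
Product: 24 (4R,5R,9R,10R)-19-acetoxy-12-iodo-13,14,15,16-tetranor-ent-labd-8(17)-en-20-al
Conditions: I2, PPh3, imidazole, CH2Cl2, 0 °C → rt
Reagents that add atoms: iodine, II
Why: Appel-type iodination of the unhindered primary alcohol by SN2 displacement of its oxyphosphonium ion, leaving the hindered aldehyde, the acetate and the 1,1-disubstituted alkene alone.

**Step 15**
Reactants: 24 (4R,5R,9R,10R)-19-acetoxy-12-iodo-13,14,15,16-tetranor-ent-labd-8(17)-en-20-al; 25 3-bromofuran-2(5H)-one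
Product: 27 (4R,5R,9R,10R)-19-acetoxy-20-oxo-ent-labda-8(17),13-dien-16,15-olide, via organozinc iodide 26 (not isolated)
Conditions: Zn dust, LiCl, THF, 40 °C; then 25, Pd(OAc)2 (3 mol%), SPhos (6 mol%), THF, rt
Reagents that add atoms: none
Why: Negishi coupling: zinc inserts into the primary C–I bond, and the alkylzinc iodide (unreactive towards the hindered, non-enolisable C20 aldehyde and the acetate) transmetalates to the alkenylpalladium bromide formed by oxidative addition of zerovalent palladium to 25, forming C12–C13 with the butenolide double bond in place.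

**Compound list**
1 | 2-bromoprop-2-en-1-ol | OCC(Br)=C | starting material
2 | 3-[(tert-butyldimethylsilyl)oxy]propanal | O=CCCO[Si](C)(C)C(C)(C)C | starting material
3 | lithium 2-lithioprop-2-en-1-olate (dilithio reagent) | [Li]OCC([Li])=C | intermediate
4 | 5-[(tert-butyldimethylsilyl)oxy]-2-methylidenepentane-1,3-diol (racemic) | OCC(=C)C(O)CCO[Si](C)(C)C(C)(C)C | intermediate
5 | 5-[(tert-butyldimethylsilyl)oxy]-2-[(phenylsulfanyl)methyl]pent-1-en-3-ol (racemic) | C=C(CSc1ccccc1)C(O)CCO[Si](C)(C)C(C)(C)C | intermediate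
6 | tert-butyl({3-[(1-ethoxyethenyl)oxy]-4-[(phenylsulfanyl)methyl]pent-4-en-1-yl}oxy)dimethylsilane (ketene acetal) | C=C(OCC)OC(CCO[Si](C)(C)C(C)(C)C)C(=C)CSc1ccccc1 | intermediate
7 | ethyl (4Z)-7-[(tert-butyldimethylsilyl)oxy]-4-[(phenylsulfanyl)methyl]hept-4-enoate | CCOC(=O)CC/C(CSc1ccccc1)=C/CCO[Si](C)(C)C(C)(C)C | intermediate
8 | (4Z)-7-[(tert-butyldimethylsilyl)oxy]-4-[(phenylsulfanyl)methyl]hept-4-enal | O=CCC/C(CSc1ccccc1)=C/CCO[Si](C)(C)C(C)(C)C | intermediate
9 | (2E,6Z)-9-[(tert-butyldimethylsilyl)oxy]-6-[(phenylsulfanyl)methyl]nona-2,6-dienal | O=C/C=C/CC/C(CSc1ccccc1)=C/CCO[Si](C)(C)C(C)(C)C | intermediate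
10 | 3-methyloxolan-2-one (α-methyl-γ-butyrolactone, racemic) | CC1CCOC1=O | starting material
11 | lithium 3-methyl-4,5-dihydrofuran-2-olate (lithium enolate of 10) | CC1=C(O[Li])OCC1 | intermediate
12 | tert-butyl(dimethyl)[(3-methyl-4,5-dihydrofuran-2-yl)oxy]silane | CC1=C(O[Si](C)(C)C(C)(C)C)OCC1 | intermediate
13 | (3S,6Z)-9-[(tert-butyldimethylsilyl)oxy]-3-[(3R)-3-methyl-2-oxooxolan-3-yl]-6-[(phenylsulfanyl)methyl]non-6-enal | CC(C)(C)[Si](C)(C)OCC/C=C(CSc1ccccc1)/CC[C@@H](CC=O)[C@]1(C)C(=O)OCC1 | intermediate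
14 | (3R)-3-{(3S,6Z)-9-[(tert-butyldimethylsilyl)oxy]-1,1-dimethoxy-6-[(phenylsulfanyl)methyl]non-6-en-3-yl}-3-methyloxolan-2-one | CC(C)(C)[Si](C)(C)OCC/C=C(CSc1ccccc1)/CC[C@@H](CC(OC)OC)[C@]1(C)C(=O)OCC1 | intermediate
15 | (2R,3S,6Z)-9-[(tert-butyldimethylsilyl)oxy]-3-(2,2-dimethoxyethyl)-2-methyl-6-[(phenylsulfanyl)methyl]-2-[2-(phenylselanyl)ethyl]non-6-enoic acid | CC(C)(C)[Si](C)(C)OCC/C=C(CSc1ccccc1)/CC[C@@H](CC(OC)OC)[C@](C)(C(=O)O)CC[Se]c1ccccc1 | intermediate
16 | (2R,3S,6Z)-9-[(tert-butyldimethylsilyl)oxy]-3-(2,2-dimethoxyethyl)-2-methyl-6-[(phenylsulfanyl)methyl]-2-[2-(phenylselanyl)ethyl]non-6-en-1-ol | CC(C)(C)[Si](C)(C)OCC/C=C(CSc1ccccc1)/CC[C@@H](CC(OC)OC)[C@](C)(CO)CC[Se]c1ccccc1 | intermediate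
17 | (2R,3S,6Z)-9-[(tert-butyldimethylsilyl)oxy]-3-(2,2-dimethoxyethyl)-2-methyl-6-[(phenylsulfanyl)methyl]-2-[2-(phenylselanyl)ethyl]non-6-en-1-yl acetate | CC(C)(C)[Si](C)(C)OCC/C=C(CSc1ccccc1)/CC[C@@H](CC(OC)OC)[C@](C)(COC(C)=O)CC[Se]c1ccccc1 | intermediate
18 | (2R,3S,6Z)-9-hydroxy-2-methyl-3-(2-oxoethyl)-6-[(phenylsulfanyl)methyl]-2-[2-(phenylselanyl)ethyl]non-6-en-1-yl acetate | OCC/C=C(CSc1ccccc1)/CC[C@@H](CC=O)[C@](C)(COC(C)=O)CC[Se]c1ccccc1 | intermediate
19 | (2R,3R,6Z)-9-hydroxy-2-methyl-3-(3-oxoprop-1-en-2-yl)-6-[(phenylsulfanyl)methyl]-2-[2-(phenylselanyl)ethyl]non-6-en-1-yl acetate | OCC/C=C(CSc1ccccc1)/CC[C@@H](C(=C)C=O)[C@](C)(COC(C)=O)CC[Se]c1ccccc1 | intermediate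
20 | primary C2 radical formed from 19 by loss of PhSe | OCC/C=C(CSc1ccccc1)/CC[C@@H](C(=C)C=O)[C@](C)(COC(C)=O)C[CH2] | intermediate
21 | monocyclic α-formyl C10 radical (ring A closed; C4 and C5 as in 19) | OCC/C=C(CSc1ccccc1)/CC[C@@H]1[C@](C)(COC(C)=O)CCC[C]1C=O | intermediate
22 | bicyclic tertiary C8 radical carrying the PhSCH2 group (rings A and B closed; C4, C5, C9, C10 as in 23) | C(Sc3ccccc3)[C]1CC[C@@H]2[C@](C)(COC(C)=O)CCC[C@@]2(C=O)[C@@H]1CCO | intermediate
23 | (4R,5R,9R,10R)-19-acetoxy-12-hydroxy-13,14,15,16-tetranor-ent-labd-8(17)-en-20-al | C=C1CC[C@@H]2[C@](C)(COC(C)=O)CCC[C@@]2(C=O)[C@@H]1CCO | intermediate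
24 | (4R,5R,9R,10R)-19-acetoxy-12-iodo-13,14,15,16-tetranor-ent-labd-8(17)-en-20-al | C=C1CC[C@@H]2[C@](C)(COC(C)=O)CCC[C@@]2(C=O)[C@@H]1CCI | intermediate
25 | 3-bromofuran-2(5H)-one | O=C1OCC=C1Br | starting material
26 | [(4R,5R,9R,10R)-19-acetoxy-20-oxo-13,14,15,16-tetranor-ent-labd-8(17)-en-12-yl]zinc iodide | C=C1CC[C@@H]2[C@](C)(COC(C)=O)CCC[C@@]2(C=O)[C@@H]1CC[Zn]I | intermediate
27 | (4R,5R,9R,10R)-19-acetoxy-20-oxo-ent-labda-8(17),13-dien-16,15-olide (CNP0109410.1) | C=C1CC[C@@H]2[C@](C)(COC(C)=O)CCC[C@@]2(C=O)[C@@H]1CCC1=CCOC1=O | target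

**Step count and risks**
Total step count: 15. Longest linear sequence: 14 steps (steps 1–5 and 7–15; step 6 is a one-step branch).

Steps most likely to fail:

1. Step 13 (proposed new method). What may go wrong: the second ring closure is slow, so the C10 radical may be lost by disproportionation or dimerisation; the chain may be diverted by reversible addition of PhS• or Bu3Sn• to the enal; facial selectivity at C10 may be incomplete. Fallback (known chemistry, stepwise, setting out from 19 and returning at 23): Bu3SnH (slow addition) and AIBN in PhH at 80 °C should effect the ordinary reductive 6-endo radical cyclisation onto the acrolein, closing ring A through the same C1–C2 bond and giving [(1R,2S)-3-formyl-2-{(3Z)-6-hydroxy-3-[(phenylsulfanyl)methyl]hex-3-en-1-yl}-1-methylcyclohexyl]methyl acetate F1 (C10–H, both epimers usable). Oxidation of the sulfide with (NH4)6Mo7O24 (cat.) and H2O2 in EtOH at 0 °C should give the allyl sulfone [(1R,2S)-3-formyl-2-{(3Z)-6-hydroxy-3-[(phenylsulfonyl)methyl]hex-3-en-1-yl}-1-methylcyclohexyl]methyl acetate F2. Pd(PPh3)4 with a catalytic secondary amine in DMSO (enamine Tsuji–Trost cyclisation, sulfinate as leaving group, attack at the internal allyl terminus C9) should then close ring B with the exocyclic methylene and the C10 quaternary centre, giving 23.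

2. Step 7. What may go wrong: low simple diastereoselectivity at C4 in the open transition state, or hydrolysis of the ketene acetal before it reacts. Fallback (auxiliary control, setting out from 8 and returning at 13): Horner–Wadsworth–Emmons olefination of 8 with diethyl {2-[(4R)-4-benzyl-2-oxo-1,3-oxazolidin-3-yl]-2-oxoethyl}phosphonate (LiCl, i-Pr2NEt, MeCN) should give (4R)-4-benzyl-3-{(2E,6Z)-9-[(tert-butyldimethylsilyl)oxy]-6-[(phenylsulfanyl)methyl]nona-2,6-dienoyl}-1,3-oxazolidin-2-one F3. Et2AlCl-promoted Mukaiyama–Michael addition of 12 in CH2Cl2 at −78 °C (chelated s-cis imide, attack anti to the benzyl group) should give (4R)-4-benzyl-3-{(3S,6Z)-9-[(tert-butyldimethylsilyl)oxy]-3-[(3R)-3-methyl-2-oxooxolan-3-yl]-6-[(phenylsulfanyl)methyl]non-6-enoyl}-1,3-oxazolidin-2-one F4. NaBH4 in THF/H2O should remove the auxiliary to give (3R)-3-{(3S,6Z)-9-[(tert-butyldimethylsilyl)oxy]-1-hydroxy-6-[(phenylsulfanyl)methyl]non-6-en-3-yl}-3-methyloxolan-2-one F5, and oxidation with DMP (the triacetoxy periodinane) returns to 13, which is acetalised to 14 as in step 7.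

3. Step 15. What may go wrong: sluggish zinc insertion or protodezincation, and decomposition of the base- and nucleophile-sensitive bromobutenolide before transmetalation. Fallback (radical capture at nickel instead of an organozinc, setting out from 24 and ending at 27): cross-electrophile coupling of 24 with 25 using NiCl2(dme), 4,4′-di-tert-butyl-2,2′-bipyridine, Ir[dF(CF3)ppy]2(dtbbpy)PF6, (Me3Si)3SiH and Na2CO3 in DME under blue LEDs, in which a silyl radical abstracts iodine from C12 and the C12 radical is captured by the alkenylnickel bromide formed from 25.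

**Further compounds**
F1 | step 13 | [(1R,2S)-3-formyl-2-{(3Z)-6-hydroxy-3-[(phenylsulfanyl)methyl]hex-3-en-1-yl}-1-methylcyclohexyl]methyl acetate (both C10 epimers) | OCC/C=C(CSc1ccccc1)/CC[C@@H]1[C@](C)(COC(C)=O)CCCC1C=O
F2 | step 13 | [(1R,2S)-3-formyl-2-{(3Z)-6-hydroxy-3-[(phenylsulfonyl)methyl]hex-3-en-1-yl}-1-methylcyclohexyl]methyl acetate (both C10 epimers) | OCC/C=C(CS(=O)(=O)c1ccccc1)/CC[C@@H]1[C@](C)(COC(C)=O)CCCC1C=O
F3 | step 7 | (4R)-4-benzyl-3-{(2E,6Z)-9-[(tert-butyldimethylsilyl)oxy]-6-[(phenylsulfanyl)methyl]nona-2,6-dienoyl}-1,3-oxazolidin-2-one | O=C(/C=C/CC/C(CSc1ccccc1)=C/CCO[Si](C)(C)C(C)(C)C)N1[C@H](Cc2ccccc2)COC1=O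
F4 | step 7 | (4R)-4-benzyl-3-{(3S,6Z)-9-[(tert-butyldimethylsilyl)oxy]-3-[(3R)-3-methyl-2-oxooxolan-3-yl]-6-[(phenylsulfanyl)methyl]non-6-enoyl}-1,3-oxazolidin-2-one | CC(C)(C)[Si](C)(C)OCC/C=C(CSc1ccccc1)/CC[C@@H](CC(=O)N1[C@H](Cc2ccccc2)COC1=O)[C@]1(C)C(=O)OCC1
F5 | step 7 | (3R)-3-{(3S,6Z)-9-[(tert-butyldimethylsilyl)oxy]-1-hydroxy-6-[(phenylsulfanyl)methyl]non-6-en-3-yl}-3-methyloxolan-2-one | CC(C)(C)[Si](C)(C)OCC/C=C(CSc1ccccc1)/CC[C@@H](CCO)[C@]1(C)C(=O)OCC1
F0 | step 15 | none | none
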